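The readings stem from a simulated flask with made-up constants, and the scatter is random.

4 questions stood before me: what share of Q had reacted after 40 h in larch, cedar and ash, and whether raising D changed that share. In each flask Q was fed into D and L.

| flask | Q | D | L | remark | time |
|---|---|---|---|---|---|
| eta | 39 mM (fed, over 4.0 h) | 0.55 equiv | 3 equiv | run made earlier |  |
| beta | 39 mM (fed, over 4.0 h) | 0.70 equiv | 3 equiv | run made earlier |  |
| epsilon | 39 mM (fed, over 4.0 h) | 1 equiv | 3 equiv | run made earlier |  |
| larch | 39 mM (fed, over 4.0 h) | 0.500 equiv | 3.00 equiv |  | 40 h |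
| cedar | 39 mM (fed, over 4.0 h) | 0.650 equiv | 3.00 equiv |  | 40 h |
| ash | 39 mM (fed, over 4.0 h) | 0.850 equiv | 3.00 equiv |  | 40 h |

| run | time / h | Q / % | E / % |
|---|---|---|---|
| eta | 1.50 | 36.8 | 2.5 |
| eta | 4.00 | 100.2 | 1.3 |
| eta | 8.00 | 97.4 | 2.4 |
| eta | 20.0 | 93.2 | 7.2 |
| beta | 2.50 | 60.2 | 0.1 |
| beta | 8.00 | 96.2 | 3.3 |
| beta | 12.0 | 95.2 | 4.5 |
| beta | 20.0 | 93.3 | 7.2 |
| epsilon | 5.00 | 96.8 | 0.8 |
| epsilon | 10.0 | 95.5 | 3.4 |
| epsilon | 15.0 | 94.6 | 6.7 |
| epsilon | 20.0 | 91.0 | 8.2 |

(scatter of a reading: 1 percentage point)

- the earlier runs were read with a standard deviation of 1 percentage point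
- percentages count the whole charge, also what has not yet gone in

- part of the Q that has reacted at the end, larch
- part of the Q that has reacted at the end, cedar
- part of the Q that has reacted at the end, ash
- what raising the equivalents of D from its lowest to its highest value here does to the part of the Q that has reacted (changes below 5 percentage points count as none) (it rises / no change / it falls)

First I asked where the reacted Q went. In the epsilon run at 20.0 h, Q and E summed to 99.2%, so I read E as the reacted share.

Next I asked what D did. At 20.0 h, E stood at 7.2%, 7.2% and 8.2% for 0.55 equiv, 0.70 equiv and 1 equiv of D. That spread of 1 percentage point is about one standard deviation, so I pooled the runs, with a mean of 7.53%.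

Then I set the clock. A steady feed delivers Q on average at 2.00 h, so I counted from there. I assumed a pseudo-first-order loss, proportional to cQ, which gave a rate constant of 0.00435 /h. The half-life of Q under this slow loss, ln(2) divided by that constant, was 159 h.

That is longer than the run, so I took each flask to be still far from any end state at 40 h. My number was 15.2% for each flask. Stretched the same way, the D spread became 2.1 points, less than the 5 points that counts.

The weak link was that single mean of E. I reforged it from the separate Q column, which gave a loss of 7.50% at 20.0 h. Scatter alone put about 1.2 points on my number. The curve beyond 20.0 h stayed unmeasured.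

The forecast gave 14.5%, 15% and 15.5%, with the trend no change. It held that “the rate barely depends on D”.

The flasks gave 10.8%, 11.6% and 12.6%, a change of 1.8 points, so the trend was no change. The forecast held on all four counts.

    Q + J → Z + E (k = 7.50 /M/h)
    D ⇌ X (K = 0.690, k = 0.0370 /h)
    J + Z ⇌ L, settled at all times (K = 1.10 × 10⁵ /M)
    Z + D ⇌ G (K = 5.80 × 10⁵ /M, k = 4.30 /M/h)

In cedar at 5.69 h, the half-life of Q by the step to Z and E was 150 h, long against the 40 h run. Cedar kept 88% of its Q, more than the 84.8% that my 159 h half-life had given.

The neighbour flask is cedar at 160 mM of Q. My half-life contains no charge, so it gives 15.2% again. The computed flask gave 18.1%.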